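All runs stem from a simulated flask on assumed constants; the scatter is artificial.

Sunday's Cat over Saturday's is 0.330, and the dispute is over what that ratio does to the rate.

| flask | Sub | Rgt | Cat | time |
|---|---|---|---|---|
| Saturday's | 50.0 mM | 60.0 mM | 0.100 mM |  |
| Friday's | 25.0 mM | 35.0 mM | 0.100 mM |  |
| Tuesday's | 50.0 mM | 120 mM | 0.100 mM |  |
| Thursday's | 100 mM | 60.0 mM | 0.100 mM |  |
| Sunday's | 50.0 mM | 20.0 mM | 0.0330 mM | 24 min |

| run | time / min | [Sub] / mM |
|---|---|---|
| Saturday's run | 0.96 | 49.6 |
| Saturday's run | 1.5 | 49.0 |
| Saturday's run | 2.4 | 47.0 |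
| Saturday's run | 3.8 | 46.0 |
| Saturday's run | 6.0 | 44.4 |
| Saturday's run | 9.6 | 41.4 |
| Saturday's run | 15 | 38.2 |
| Saturday's run | 24 | 32.0 |
| Friday's run | 0.96 | 24.7 |
| Friday's run | 1.5 | 24.2 |
| Friday's run | 2.4 | 23.5 |
| Friday's run | 3.8 | 23.1 |
| Friday's run | 6.0 | 22.3 |
| Friday's run | 9.6 | 20.8 |
| Friday's run | 15 | 18.4 |
| Friday's run | 24 | 14.8 |
| Tuesday's run | 0.96 | 48.4 |
| Tuesday's run | 1.5 | 46.7 |
| Tuesday's run | 2.4 | 44.9 |
| Tuesday's run | 3.8 | 43.0 |
| Tuesday's run | 6.0 | 39.1 |
| Tuesday's run | 9.6 | 33.7 |
| Tuesday's run | 15 | 26.2 |
| Tuesday's run | 24 | 14.4 |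
| Thursday's run | 0.96 | 98.4 |
| Thursday's run | 1.5 | 97.4 |
| Thursday's run | 2.4 | 96.6 |
| Thursday's run | 3.8 | 95.0 |
| Thursday's run | 6.0 | 91.8 |
| Thursday's run | 9.6 | 86.7 |
| Thursday's run | 15 | 81.6 |
| Thursday's run | 24 | 74.5 |

(readings scatter by 0.3 mM)

1. apparent order in [Rgt] of the starting rate, round the charge of the Saturday's run (the rate where two percent of its Sub have turned into Prd)
2. apparent order in [Sub] of the starting rate, round the charge of the Saturday's run (the rate where two percent of its Sub have turned into Prd) (one fixed amount of Prd, the same in the runs compared)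
3. the Friday's run starts with 25.0 mM less of Sub and of Rgt than the Saturday's run, and with no Prd. Compared where both hold the same amount of Sub, once fifteen percent of what the Friday's run was charged with has turned into Prd, is the Friday's run faster, slower or alike (within a tenth)?
4. Sub in the Sunday's run at 24 min, as a share of the Sub charged

- Overall: Sub + Rgt -> Prd, with Cat as catalyst.
- Constant volume, constant temperature.
- What is held in complexes is read along with the free species.
- An order is taken over about fifteen percent of the charge, up and down.

Sunday's run holds 20.0 mM of Rgt against 50.0 mM of Sub, so Rgt is the limiting reagent. Its end state keeps 30.0 mM of Sub, 60.0% of the charge. The question is how far it gets in 24 min.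

Saturday's run gives the pace. Rgt falls one for one with Sub. By 6.0 min, Tuesday's run had used 1.95 times the Sub of Saturday's run, on 2.00 times the Rgt. So at a given Sub and Cat the loss looks pseudo-first-order in [Rgt].

I call its constant the Rgt clock: the natural log of Rgt charged over Rgt left, divided by the time. Saturday's reading at 9.6 min gives 0.0161 /min. Sunday's run starts at the same [Sub], so the clock should carry over, apart from Cat.

Two chemists part here. The first says the clock follows [Cat], so it scales by 0.330. Rgt then decays over 24 min and leaves 95.2% of the Sub.

The second points to Thursday's run. With Sub raised by a factor of 2.00 at equal Rgt, it used 1.46 times the Sub of Saturday's run by 6.0 min. She reads a route that follows Sub and ignores Cat, and she keeps the clock unchanged. That leaves 87.2%.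

The first replies that a partly filled Cat also rises with Sub. Each run held 0.100 mM of Cat, so no run tests [Cat] directly. The steps in Sub still speak. By 6.0 min, Sub used per Rgt charged in Saturday's run was 1.21 times that of Friday's run, on 2.00 times the Sub. Thursday's run then stood 1.46 times above Saturday's run, on 2.00 times the Sub. A simple filling curve gives a smaller step at higher Sub, but these readings show a larger one. I take the two numbers as my bounds and lean to the lower.

The forecast stands on the first side. It says “Sunday assumes first order in Cat, which is untested”, and it gives 95%, between 91.5% and 96.5%. Its orders are 0.92 in Rgt and 0.25 in Sub, and it calls Friday's run faster.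

The flask gives 89.5% for Sunday's run, orders of 1.0 in Rgt and 0.45 in Sub, and Friday's run alike.

    Cat + Sub ⇌ Cat.Sub, settled at all times (179.0 /M)
    Cat.Sub + Rgt → Prd + Cat (337.8 /M/min)
    Cat.Sub + Sub ⇌ Cat.Sub2, settled at all times (114.0 /M)
    Sub + Rgt → Prd (0.2328 /M/min)

That share makes Sunday's clock 0.0127 /min, while the bare step at Sunday's Sub gives 0.0116 /min. Against Saturday's clock, Cat's part reads 0.317. The Cat view keeps its ground at thinner Sub: at Friday's charge, the Cat route gives 0.00829 /min, more than the bare step's 0.00582 /min. Saturday's clock puts 12.5 mM of Prd in Tuesday's run at 6.83 min, and that run reached it at 7.02 min.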